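The retrosynthesis cuts (a) C2–C1' between flavanone ring C and ring B. (b) In the same operation C2 is re-joined to C4, so C3 becomes the CH2 bridge of a cyclopropanol fused to a five-membered benzofuran ring. It also cuts (c) the C3'–C8'' biaryl bond and (d) O1''–C2'' and C2''=C3'' of the flavone, which leads back to a chalcone.
Enabling feature: C2 is alpha to ring oxygen O1 and beta to the C4 ketone on ring A. It is therefore the radical released when the O-radical of a 6b-hydroxycyclopropa[b]benzofuran breaks its central C–C bond. O1 and the aryl ketone bias that scission toward five- to six-membered ring expansion.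
Forward, flavone half: acetophenone, benzyl ether, iodide, chalcone, flavone ring, then Suzuki–Miyaura coupling to an aryl bromide that holds ring B and the whole flavone.
Forward, ring A half: 4,6-dihydroxybenzofuranone, O-methyl, O-benzyl, silyl enol ether, then Simmons–Smith reaction to a racemic fused cyclopropanol.
Union: a photoredox/nickel arylative ring expansion makes ring C, the C4 ketone, the C2–C1' bond and C2 at once. Neutral hydrogenolysis then frees the three phenols.
Stereochemistry: C2 (S) is the only stereocentre. It comes from the chiral bioxazoline on nickel (racemic cyclopropanol to planar radical, enantioconvergent), and no base or Lewis acid follows.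

Key step: step 10

Assumption 1: the sense of induction of the nickel/bioxazoline pair at C2 cannot be derived safely from models. The ligand enantiomer that furnishes the drawn configuration is the one used, as judged from a trial run with 4-bromoanisole.
Assumption 2: the C3'–C8'' axis bears only three small ortho groups and the target string gives no axial descriptor, so the axis is treated as freely rotating.

Step 1
Reactants: 1 1-(2,6-dihydroxy-4-methoxyphenyl)ethan-1-one
Product: 2 1-[2-(benzyloxy)-6-hydroxy-4-methoxyphenyl]ethan-1-one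
Conditions: BnBr (1.0 equiv), K2CO3, acetone, reflux
Reagents that add atoms: benzyl bromide, BrCc1ccccc1
Why: Williamson ether synthesis; after the first O-benzylation the remaining hydroxyl is held in a hydrogen bond to the ketone and is much less nucleophilic, so one equivalent of halide should stop at the mono ether.

Step 2
Reactants: 2 1-[2-(benzyloxy)-6-hydroxy-4-methoxyphenyl]ethan-1-one
Product: 3 1-[6-(benzyloxy)-2-hydroxy-3-iodo-4-methoxyphenyl]ethan-1-one
Conditions: NIS (1.05 equiv), CF3CO2H (10 mol %), MeCN, 0 °C to rt
Reagents that add atoms: N-iodosuccinimide, O=C1CCC(=O)N1I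
Why: Electrophilic aromatic iodination; C3 is activated by the ortho hydroxyl, the ortho methoxy and the para benzyloxy group and is less crowded than C5 between two ethers, so iodine should enter at the carbon that becomes C8'' of the flavone.

Step 3
Reactants: 3 1-[6-(benzyloxy)-2-hydroxy-3-iodo-4-methoxyphenyl]ethan-1-one; 4 4-(benzyloxy)benzaldehyde
Product: 5 (E)-1-[6-(benzyloxy)-2-hydroxy-3-iodo-4-methoxyphenyl]-3-[4-(benzyloxy)phenyl]prop-2-en-1-one
Conditions: KOH, EtOH/H2O, rt
Reagents that add atoms: none
Why: Claisen–Schmidt condensation of a methyl ketone with a non-enolisable aldehyde; dehydration of the aldol gives the conjugated E-enone.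

Step 4
Reactants: 5 (E)-1-[6-(benzyloxy)-2-hydroxy-3-iodo-4-methoxyphenyl]-3-[4-(benzyloxy)phenyl]prop-2-en-1-one
Product: 6 5-(benzyloxy)-2-[4-(benzyloxy)phenyl]-8-iodo-7-methoxy-4H-chromen-4-one
Conditions: I2 (10 mol %), DMSO, 120 °C
Reagents that add atoms: none
Why: Iodine/DMSO oxidative cyclisation of a 2'-hydroxychalcone; 6-endo oxa-Michael closure, alpha-iodination and loss of HI give the flavone while DMSO re-oxidises HI, and the benzyl ethers and the aryl iodide are not expected to react.

Step 5
Reactants: 6 5-(benzyloxy)-2-[4-(benzyloxy)phenyl]-8-iodo-7-methoxy-4H-chromen-4-one; 7 (5-bromo-2-methoxyphenyl)boronic acid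
Product: 8 5-(benzyloxy)-2-[4-(benzyloxy)phenyl]-8-(5-bromo-2-methoxyphenyl)-7-methoxy-4H-chromen-4-one
Conditions: Pd(PPh3)4 (5 mol %), K2CO3, DME/H2O, 80 °C
Reagents that add atoms: none
Why: Suzuki–Miyaura coupling of a doubly ortho-substituted aryl iodide; zerovalent palladium inserts into the carbon–iodine bond of 6 far faster than into the electron-rich carbon–bromine bond para to methoxy, so the bromide is kept for step 10.

Step 6
Reactants: 9 4,6-dihydroxybenzofuran-3(2H)-one
Product: 10 4-hydroxy-6-methoxybenzofuran-3(2H)-one
Conditions: MeI (1.0 equiv), K2CO3 (1.0 equiv), acetone, rt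
Reagents that add atoms: iodomethane, CI
Why: Williamson methylation; the 6-hydroxyl is para to the ketone (a vinylogous acid) and free, whereas the 4-hydroxyl is hydrogen-bonded to the ketone, so one equivalent of base and halide should alkylate O6 only.

Step 7
Reactants: 10 4-hydroxy-6-methoxybenzofuran-3(2H)-one
Product: 11 4-(benzyloxy)-6-methoxybenzofuran-3(2H)-one
Conditions: BnBr, K2CO3, DMF, 50 °C
Reagents that add atoms: benzyl bromide, BrCc1ccccc1
Why: Williamson benzylation of the remaining phenol, which is far more acidic than the C2 methylene, so O-alkylation should prevail over C-alkylation.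

Step 8
Reactants: 11 4-(benzyloxy)-6-methoxybenzofuran-3(2H)-one
Product: 12 {[4-(benzyloxy)-6-methoxybenzofuran-3-yl]oxy}trimethylsilane
Conditions: Me3SiOTf, Et3N, CH2Cl2, 0 °C
Reagents that add atoms: trimethylsilyl triflate, C[Si](C)(C)OS(=O)(=O)C(F)(F)F
Why: Soft enolisation and O-silylation; the enol form is an aromatic benzofuran, which favours clean formation of the only possible silyl enol ether.

Step 9
Reactants: 12 {[4-(benzyloxy)-6-methoxybenzofuran-3-yl]oxy}trimethylsilane
Product: 14 (±)-6-(benzyloxy)-4-methoxy-1,1a-dihydro-6bH-cyclopropa[b]benzofuran-6b-ol, via trimethylsilyl ether 13 (not isolated)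
Conditions: Et2Zn (2 equiv), CH2I2 (4 equiv), CH2Cl2, 0 °C to rt; then K2CO3 (cat.), MeOH, 0 °C
Reagents that add atoms: diiodomethane, ICI
Why: Simmons–Smith cyclopropanation (Furukawa variant) of a silyl enol ether; the C2=C3 bond carries two oxygen donors and is the most electron-rich pi bond, the methylene is delivered suprafacially so only the cis-fused racemate can form, and mild methanolysis frees the cyclopropanol.

Step 10
Reactants: 8 5-(benzyloxy)-2-[4-(benzyloxy)phenyl]-8-(5-bromo-2-methoxyphenyl)-7-methoxy-4H-chromen-4-one; 14 (±)-6-(benzyloxy)-4-methoxy-1,1a-dihydro-6bH-cyclopropa[b]benzofuran-6b-ol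
Product: 16 (2S)-5-(benzyloxy)-2-{3-[5-(benzyloxy)-2-[4-(benzyloxy)phenyl]-7-methoxy-4-oxo-4H-chromen-8-yl]-4-methoxyphenyl}-7-methoxychroman-4-one, via 4-oxochroman-2-yl radical 15 (not isolated)
Conditions: NiBr2(dme) (10 mol %), chiral 4,4'-diisopropyl-4,4',5,5'-tetrahydro-2,2'-bioxazole (12 mol %) of the sense that gives (2S)-16, 4CzIPN (2 mol %), 2,4,6-collidine (2 equiv), 14 (1.5 equiv), DMA, 450 nm LED, 15 °C
Reagents that add atoms: none
Why: Proposed new method: the excited photocatalyst removes one electron from the electron-rich, not yet acylated ring A of 14 while collidine takes the O–H proton, and the cyclopropyloxy radical so formed breaks the bond shared by the three- and the five-membered ring (C2–C4 in flavanone numbering), which widens the five-membered ring to the six-membered ring C, creates the C4 ketone and leaves radical 15 at C2; no ring is closed by bond formation, ring C arises by this scission alone. The scission selectivity that the step needs is secured by O1, which stabilises the C2 radical, and by the aryl ketone, to which the primary radical from the alternative outer-bond scission can add back in 3-exo fashion (the 1,2-acyl shift of the Dowd–Beckwith ring expansion) faster than the dilute nickel complex should capture it, so that both paths drain into 15. Zerovalent nickel inserts into the only carbon–bromine bond of 8, the divalent aryl nickel bromide captures 15, reductive elimination from trivalent nickel forms C2–C1', and the photocatalyst radical anion reduces monovalent nickel back, so the step is redox-neutral and loses only HBr to collidine. C2 is the only new stereocentre: both enantiomers of racemic 14 give the same planar radical, its capture is reversible, and the chiral bioxazoline on nickel chooses the face in the reductive elimination, helped by the very different flanks of C2 (aryl-bound O1 against CH2–C=O). The closest known reaction types are the photoredox/nickel ring-opening arylation of cyclopropanols and 1-arylcycloalkanols with aryl halides, the oxidative ring expansion of 1-oxybicyclo[n.1.0]alkanes through beta-keto radicals, and the enantioconvergent nickel arylation of alpha-oxy, alpha-amino and benzylic radicals with chiral bis(oxazoline)-type ligands; new is their merger on a fused cyclopropanol. Chemoselectivity rests on ring A of 14 being the most easily oxidised arene present (all other oxygenated rings are acylated, vinylogously acylated or brominated), and the weak base at ambient temperature should not open ring C of 16, so C2 should keep its configuration.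

Step 11
Reactants: 16 (2S)-5-(benzyloxy)-2-{3-[5-(benzyloxy)-2-[4-(benzyloxy)phenyl]-7-methoxy-4-oxo-4H-chromen-8-yl]-4-methoxyphenyl}-7-methoxychroman-4-one
Product: 17 (2S)-5-hydroxy-2-{3-[5-hydroxy-2-(4-hydroxyphenyl)-7-methoxy-4-oxo-4H-chromen-8-yl]-4-methoxyphenyl}-7-methoxychroman-4-one (CNP0288780.1)
Conditions: H2 (1 atm), Pd/C (10 wt %), THF/EtOAc, rt
Reagents that add atoms: none
Why: Catalytic hydrogenolysis of three aryl benzyl ethers under neutral conditions, which avoids the base- or Lewis-acid-induced opening to the chalcone that would racemise C2; the flavone double bond, the aryl ketone and the cyclic C2–O1 bond should react much more slowly.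

Compound list
1 | 1-(2,6-dihydroxy-4-methoxyphenyl)ethan-1-one | CC(=O)c1c(O)cc(OC)cc1O | starting material
2 | 1-[2-(benzyloxy)-6-hydroxy-4-methoxyphenyl]ethan-1-one | CC(=O)c1c(O)cc(OC)cc1OCc1ccccc1 | intermediate
3 | 1-[6-(benzyloxy)-2-hydroxy-3-iodo-4-methoxyphenyl]ethan-1-one | CC(=O)c1c(O)c(I)c(OC)cc1OCc1ccccc1 | intermediate
4 | 4-(benzyloxy)benzaldehyde | O=Cc1ccc(OCc2ccccc2)cc1 | starting material
5 | (E)-1-[6-(benzyloxy)-2-hydroxy-3-iodo-4-methoxyphenyl]-3-[4-(benzyloxy)phenyl]prop-2-en-1-one | O=C(/C=C/c1ccc(OCc2ccccc2)cc1)c1c(O)c(I)c(OC)cc1OCc1ccccc1 | intermediate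
6 | 5-(benzyloxy)-2-[4-(benzyloxy)phenyl]-8-iodo-7-methoxy-4H-chromen-4-one | COc1cc(OCc2ccccc2)c2c(=O)cc(-c3ccc(OCc4ccccc4)cc3)oc2c1I | intermediate
7 | (5-bromo-2-methoxyphenyl)boronic acid | COc1ccc(Br)cc1B(O)O | starting material
8 | 5-(benzyloxy)-2-[4-(benzyloxy)phenyl]-8-(5-bromo-2-methoxyphenyl)-7-methoxy-4H-chromen-4-one | COc1ccc(Br)cc1-c1c(OC)cc(OCc2ccccc2)c2c(=O)cc(-c3ccc(OCc4ccccc4)cc3)oc12 | intermediate
9 | 4,6-dihydroxybenzofuran-3(2H)-one | O=C1COc2cc(O)cc(O)c12 | starting material
10 | 4-hydroxy-6-methoxybenzofuran-3(2H)-one | COc1cc(O)c2c(c1)OCC2=O | intermediate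
11 | 4-(benzyloxy)-6-methoxybenzofuran-3(2H)-one | COc1cc(OCc2ccccc2)c2c(c1)OCC2=O | intermediate
12 | {[4-(benzyloxy)-6-methoxybenzofuran-3-yl]oxy}trimethylsilane | COc1cc(OCc2ccccc2)c2c(O[Si](C)(C)C)coc2c1 | intermediate
13 | (±)-trimethylsilyl ether of 14, cis-fused, one enantiomer drawn | COc1cc(OCc2ccccc2)c2c(c1)O[C@H]1C[C@]12O[Si](C)(C)C | intermediate
14 | (±)-6-(benzyloxy)-4-methoxy-1,1a-dihydro-6bH-cyclopropa[b]benzofuran-6b-ol, cis-fused, one enantiomer drawn | COc1cc(OCc2ccccc2)c2c(c1)O[C@H]1C[C@]12O | intermediate
15 | 5-(benzyloxy)-7-methoxy-4-oxochroman-2-yl radical | COc1cc(OCc2ccccc2)c2c(c1)O[CH]CC2=O | intermediate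
16 | (2S)-5-(benzyloxy)-2-{3-[5-(benzyloxy)-2-[4-(benzyloxy)phenyl]-7-methoxy-4-oxo-4H-chromen-8-yl]-4-methoxyphenyl}-7-methoxychroman-4-one | COc1cc(OCc2ccccc2)c2c(c1)O[C@H](c1ccc(OC)c(-c3c(OC)cc(OCc4ccccc4)c4c(=O)cc(-c5ccc(OCc6ccccc6)cc5)oc34)c1)CC2=O | intermediate
17 | (2S)-5-hydroxy-2-{3-[5-hydroxy-2-(4-hydroxyphenyl)-7-methoxy-4-oxo-4H-chromen-8-yl]-4-methoxyphenyl}-7-methoxychroman-4-one | COc1cc(O)c2c(c1)O[C@H](c1ccc(OC)c(-c3c(OC)cc(O)c4c(=O)cc(-c5ccc(O)cc5)oc34)c1)CC2=O | target

Total step count: 11. Longest linear sequence: 7 (steps 1 to 5, 10, 11).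

Steps most likely to fail

Step 10. Several processes are at risk.
- Facial selectivity in the reductive elimination at nickel may be poor.
- The unrearranged primary radical may be captured before the acyl shift.
- The C2 radical may be lost by oxidation or beta-hydride elimination.
- Enantiopurity may erode through hydrogen abstraction at the doubly activated C2–H of the product by bromine radicals.

The fallback sets out from 14 and 8, comes back at 16, and uses known chemistry only.
- Compound 14 is oxidised with FeCl3 in DMF at 0 °C. The same ring-expanding scission is followed by chlorine transfer and should give (±)-5-(benzyloxy)-2-chloro-7-methoxychroman-4-one F1.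
- F1 loses HCl with NaOAc in MeOH to give 5-(benzyloxy)-7-methoxy-4H-chromen-4-one F2.
- Compound 8 is borylated (Pd(OAc)2, XPhos, B2(OH)4, KOAc, EtOH, 80 °C) to {3-[5-(benzyloxy)-2-[4-(benzyloxy)phenyl]-7-methoxy-4-oxo-4H-chromen-8-yl]-4-methoxyphenyl}boronic acid F3.
- F2 and F3 are joined by asymmetric conjugate addition of an arylboronic acid to a chromone (Pd(OCOCF3)2, t-BuPyOx in the antipode that leads to 2S, NH4PF6, H2O, ClCH2CH2Cl, 60 °C). This is base-free and should give 16.

Step 9. Carbenoid transfer may be sluggish because the double bond is part of an aromatic furan ring. Zinc iodide may also open the acid-sensitive, doubly oxygenated cyclopropane. The fallback sets out from 11, comes back at 14, and forms a different bond of the three-membered ring.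
- The lithium enolate of 11 (LiN(SiMe3)2, THF, −78 °C) is C-alkylated with Bu3SnCH2I to (±)-4-(benzyloxy)-6-methoxy-2-[(tributylstannyl)methyl]benzofuran-3(2H)-one F4.
- TiCl4 in CH2Cl2 at −78 °C then activates the ketone for 3-exo attack by the carbon–tin bond, the known cyclopropanol closure of beta-stannyl ketones. This gives 14 after aqueous work-up.

Step 5. Oxidative addition and transmetalation may be slow at the doubly ortho-substituted iodide. Protodeboronation may compete, and halide selectivity may be lost, with chain growth through the carbon–bromine bond. The fallback sets out from 3 (with 7 and 4), comes back at 8, and changes the order of events so that the crowded biaryl bond is made before the pyranone ring exists.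
- Compounds 3 and 7 are coupled (Pd(PPh3)4, K2CO3, DME/H2O, 70 °C) next to the small free hydroxyl to give 1-[6-(benzyloxy)-3-(5-bromo-2-methoxyphenyl)-2-hydroxy-4-methoxyphenyl]ethan-1-one F5.
- Claisen–Schmidt condensation of F5 with 4 (KOH, EtOH) gives (E)-1-[6-(benzyloxy)-3-(5-bromo-2-methoxyphenyl)-2-hydroxy-4-methoxyphenyl]-3-[4-(benzyloxy)phenyl]prop-2-en-1-one F6.
- I2 (cat.) in DMSO at 120 °C closes and oxidises F6 to 8.

Further compounds
F1 | step 10 | (±)-5-(benzyloxy)-2-chloro-7-methoxychroman-4-one | COc1cc(OCc2ccccc2)c2c(c1)OC(Cl)CC2=O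
F2 | step 10 | 5-(benzyloxy)-7-methoxy-4H-chromen-4-one | COc1cc(OCc2ccccc2)c2c(=O)ccoc2c1
F3 | step 10 | {3-[5-(benzyloxy)-2-[4-(benzyloxy)phenyl]-7-methoxy-4-oxo-4H-chromen-8-yl]-4-methoxyphenyl}boronic acid | COc1ccc(B(O)O)cc1-c1c(OC)cc(OCc2ccccc2)c2c(=O)cc(-c3ccc(OCc4ccccc4)cc3)oc12
F4 | step 9 | (±)-4-(benzyloxy)-6-methoxy-2-[(tributylstannyl)methyl]benzofuran-3(2H)-one | COc1cc(OCc2ccccc2)c2c(c1)OC(C[Sn](CCCC)(CCCC)CCCC)C2=O
F5 | step 5 | 1-[6-(benzyloxy)-3-(5-bromo-2-methoxyphenyl)-2-hydroxy-4-methoxyphenyl]ethan-1-one | CC(=O)c1c(O)c(-c2cc(Br)ccc2OC)c(OC)cc1OCc1ccccc1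
F6 | step 5 | (E)-1-[6-(benzyloxy)-3-(5-bromo-2-methoxyphenyl)-2-hydroxy-4-methoxyphenyl]-3-[4-(benzyloxy)phenyl]prop-2-en-1-one | O=C(/C=C/c1ccc(OCc2ccccc2)cc1)c1c(O)c(-c2cc(Br)ccc2OC)c(OC)cc1OCc1ccccc1
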